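**Plan**
1. Cuts: the quinone is unmasked last from a 1,4-dimethoxynaphthalene; the side chain is cut at C-6′–C-7′ (CH2 to CH(CH3)); the left half at aryl–C-1′; the right half at C-8′–C-9′, C-14′–ring C-1, ring C-1=C-2 and ring C-3–C-4 (ring C-1 carries the chain, C-3 the 6-methylheptan-2-yl group, C-2 lies between them).
2. Enabling feature: C-7′ bears only H, CH3 and two unbranched CH2 neighbours; CH3–C-7′–C-8′ is the skeleton of propylene oxide, so C-7′ can be an (R)-alkan-2-yl sulfonate that the C-6′ carbanion displaces from the back.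
3. Left half: the bromo-dimethoxy-methylnaphthalene is joined to (S)-citronellyl bromide, the alkene is cleaved and the end converted to a bromide.
4. Right half: (S)-citronellyl Grignard opens (R)-propylene oxide; alkene cleavage and addition to acrolein give a vinyl ketone; Michael addition of (R)-citronellal and McMurry coupling close the cyclopentene (the only ring formed); hydrogenation, then tosylation.
5. Union at C-6′–C-7′ by copper-catalysed Grignard/secondary tosylate coupling, then oxidative demethylation to the naphthoquinone.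
6. Stereochemistry: C-3′ and C-11′ from (S)-citronellyl bromide (used twice); C-7′ from (R)-propylene oxide with inversion in the key step; the CH(CH3) next to the ring from (R)-citronellal; ring C-3 by catalyst control (enamine Michael); ring C-1 by hydrogenation anti to the C-3 substituent.

Key step: step 15

Assumption: the ring is the cis-(1R,3S)-1,3-disubstituted cyclopentane that the SMILES encodes, and 2-bromo-1,4-dimethoxy-3-methylnaphthalene (1) is taken as purchasable (otherwise one bromination from 1,4-dimethoxy-2-methylnaphthalene).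

**Route**

Step 1
Reactants: 1 2-bromo-1,4-dimethoxy-3-methylnaphthalene; 2 (S)-citronellyl bromide [(6S)-8-bromo-2,6-dimethyloct-2-ene]
Product: 4 2-[(3S)-3,7-dimethyloct-6-en-1-yl]-1,4-dimethoxy-3-methylnaphthalene, via arylmagnesium bromide 3 (not isolated)
Conditions: Mg, THF, 50 °C; then 2, Li2CuCl4 (3 mol %), THF/NMP, 0 °C to rt
Reagents that add atoms: none
Why: Copper-catalysed cross-coupling of an aryl Grignard reagent with a primary alkyl bromide; the C-3′ stereocentre lies two carbons from the reacting centre and is carried over unchanged.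

Step 2
Reactants: 4 2-[(3S)-3,7-dimethyloct-6-en-1-yl]-1,4-dimethoxy-3-methylnaphthalene
Product: 6 (4R)-6-(1,4-dimethoxy-3-methylnaphthalen-2-yl)-4-methylhexan-1-ol, via aldehyde 5 (not isolated)
Conditions: OsO4 (2 mol %), NaIO4, 2,6-lutidine, dioxane/H2O, rt; extractive work-up; then NaBH4, MeOH, 0 °C
Reagents that add atoms: osmium tetroxide, O=[Os](=O)(=O)=O (catalytic oxygen carrier); sodium periodate, [Na+].[O-]I(=O)(=O)=O (terminal oxidant)
Why: Lemieux–Johnson cleavage removes the isopropylidene carbon without touching the electron-rich arene (which ozone could attack), and borohydride reduction gives the primary alcohol; no stereocentre is involved.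

Step 3
Reactants: 6 (4R)-6-(1,4-dimethoxy-3-methylnaphthalen-2-yl)-4-methylhexan-1-ol
Product: 7 2-[(3R)-6-bromo-3-methylhexyl]-1,4-dimethoxy-3-methylnaphthalene
Conditions: CBr4, PPh3, CH2Cl2, 0 °C
Reagents that add atoms: carbon tetrabromide, BrC(Br)(Br)Br
Why: Appel reaction of a primary alcohol under neutral conditions that leave the aryl methyl ethers and the stereocentre alone.

Step 4
Reactants: 2 (S)-citronellyl bromide; 8 (R)-propylene oxide [(2R)-2-methyloxirane]
Product: 10 (2R,6R)-6,10-dimethylundec-9-en-2-ol, via (S)-citronellylmagnesium bromide 9 (not isolated)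
Conditions: Mg, THF, 40 °C; then 8, CuI (10 mol %), THF, −30 to 0 °C; aq NH4Cl
Reagents that add atoms: none
Why: Copper-catalysed SN2 opening of the terminal epoxide at its unsubstituted CH2 joins C-8′ to C-9′; the carbinol carbon (future C-7′) is not a reacting centre and keeps the R configuration of the epoxide, and C-11′ comes unchanged from the citronellyl unit.

Step 5
Reactants: 10 (2R,6R)-6,10-dimethylundec-9-en-2-ol
Product: 11 tert-butyl{[(2R,6R)-6,10-dimethylundec-9-en-2-yl]oxy}dimethylsilane
Conditions: TBSCl, imidazole, DMF, rt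
Reagents that add atoms: tert-butyldimethylsilyl chloride, CC(C)(C)[Si](C)(C)Cl
Why: Standard silylation; the ether must survive two Grignard formations, an oxidation, the titanium coupling and the hydrogenation.

Step 6
Reactants: 11 tert-butyl{[(2R,6R)-6,10-dimethylundec-9-en-2-yl]oxy}dimethylsilane
Product: 13 (4R,8R)-8-[(tert-butyldimethylsilyl)oxy]-4-methylnonan-1-ol, via aldehyde 12 (not isolated)
Conditions: O3, CH2Cl2/MeOH, −78 °C; then NaBH4, −78 °C to rt
Reagents that add atoms: ozone, [O-][O+]=O
Why: Ozonolysis with reductive work-up cuts off the isopropylidene group and leaves C-14′ as CH2OH; the only alkene is the one to be cleaved.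

Step 7
Reactants: 13 (4R,8R)-8-[(tert-butyldimethylsilyl)oxy]-4-methylnonan-1-ol
Product: 14 {[(2R,6R)-9-bromo-6-methylnonan-2-yl]oxy}(tert-butyl)dimethylsilane
Conditions: CBr4, PPh3, CH2Cl2, 0 °C
Reagents that add atoms: carbon tetrabromide, BrC(Br)(Br)Br
Why: Appel reaction; the secondary silyl ether is stable to these neutral conditions.

Step 8
Reactants: 14 {[(2R,6R)-9-bromo-6-methylnonan-2-yl]oxy}(tert-butyl)dimethylsilane; 15 acrolein (prop-2-enal)
Product: 17 (7S,11R)-11-[(tert-butyldimethylsilyl)oxy]-7-methyldodec-1-en-3-ol (both C-3 epimers), via alkylmagnesium bromide 16 (not isolated)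
Conditions: Mg, THF, 40 °C; then 15, THF, −78 °C; aq NH4Cl
Reagents that add atoms: none
Why: Grignard 1,2-addition to acrolein forms the C-14′–ring C-1 bond and brings in ring C-1, C-5 and C-4; the carbinol centre is oxidised in the next step, so its configuration does not matter.

Step 9
Reactants: 17 (7S,11R)-11-[(tert-butyldimethylsilyl)oxy]-7-methyldodec-1-en-3-ol (both C-3 epimers)
Product: 18 (7R,11R)-11-[(tert-butyldimethylsilyl)oxy]-7-methyldodec-1-en-3-one
Conditions: 1,1,1-triacetoxy-1,1-dihydro-1,2-benziodoxol-3(1H)-one (periodinane), NaHCO3, CH2Cl2, 0 °C to rt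
Reagents that add atoms: none
Why: Periodinane oxidation of an allylic alcohol under buffered, non-basic conditions gives the polymerisation-prone vinyl ketone cleanly; it is used at once.

Step 10
Reactants: 18 (7R,11R)-11-[(tert-butyldimethylsilyl)oxy]-7-methyldodec-1-en-3-one; 19 (R)-citronellal [(3R)-3,7-dimethyloct-6-enal]
Product: 20 (2R,9R,13R)-13-[(tert-butyldimethylsilyl)oxy]-9-methyl-2-[(2R)-6-methylhept-5-en-2-yl]-5-oxotetradecanal
Conditions: (R)-2-[diphenyl(trimethylsilyloxy)methyl]pyrrolidine (10 mol %), ethyl 3,4-dihydroxybenzoate (20 mol %), 19 (3 equiv), neat, 4 °C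
Reagents that add atoms: none
Why: Enamine-catalysed Michael addition of an aldehyde to a vinyl ketone forms ring C-3–C-4; the (R)-catalyst is chosen because its diphenyl(silyloxy)methyl group shields the enamine face that would give the (2S) epimer, so ring C-3 should be set under catalyst control next to the citronellal stereocentre.

Step 11
Reactants: 20 (2R,9R,13R)-13-[(tert-butyldimethylsilyl)oxy]-9-methyl-2-[(2R)-6-methylhept-5-en-2-yl]-5-oxotetradecanal
Product: 21 tert-butyl(dimethyl){[(2R,6S)-6-methyl-9-{(3R)-3-[(2R)-6-methylhept-5-en-2-yl]cyclopent-1-en-1-yl}nonan-2-yl]oxy}silane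
Conditions: TiCl3(DME)1.5, Zn(Cu), DME, reflux; slow addition of 20 at high dilution
Reagents that add atoms: none
Why: Intramolecular McMurry coupling of the 1,5-keto aldehyde closes the five-membered ring as the C-1=C-2 alkene; no stereocentre is formed and the allylic C-3 centre is carried through.

Step 12
Reactants: 21 tert-butyl(dimethyl){[(2R,6S)-6-methyl-9-{(3R)-3-[(2R)-6-methylhept-5-en-2-yl]cyclopent-1-en-1-yl}nonan-2-yl]oxy}silane
Product: 22 tert-butyl(dimethyl){[(2R,6S)-6-methyl-9-{(1R,3S)-3-[(2R)-6-methylheptan-2-yl]cyclopentyl}nonan-2-yl]oxy}silane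
Conditions: H2 (1 atm), PtO2, EtOAc, rt
Reagents that add atoms: none
Why: Heterogeneous hydrogenation saturates both trisubstituted alkenes; syn delivery of H2 to the ring alkene from the face anti to the branched allylic substituent at C-3 should place the C-1 chain cis to it, and PtO2 is chosen because it causes little double-bond migration.

Step 13
Reactants: 22 tert-butyl(dimethyl){[(2R,6S)-6-methyl-9-{(1R,3S)-3-[(2R)-6-methylheptan-2-yl]cyclopentyl}nonan-2-yl]oxy}silane
Product: 23 (2R,6S)-6-methyl-9-{(1R,3S)-3-[(2R)-6-methylheptan-2-yl]cyclopentyl}nonan-2-ol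
Conditions: Bu4NF, THF, rt
Reagents that add atoms: none
Why: Fluoride desilylation; the molecule is otherwise a saturated hydrocarbon.

Step 14
Reactants: 23 (2R,6S)-6-methyl-9-{(1R,3S)-3-[(2R)-6-methylheptan-2-yl]cyclopentyl}nonan-2-ol
Product: 24 (2R,6S)-6-methyl-9-{(1R,3S)-3-[(2R)-6-methylheptan-2-yl]cyclopentyl}nonan-2-yl 4-methylbenzenesulfonate
Conditions: TsCl, pyridine, DMAP (cat.), CH2Cl2, 0 °C to rt
Reagents that add atoms: 4-methylbenzenesulfonyl chloride, Cc1ccc(cc1)S(Cl)(=O)=O
Why: O-Sulfonylation breaks only the O–H bond, so the carbinol carbon keeps its R configuration; the tosylate is used promptly.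

Step 15
Reactants: 7 2-[(3R)-6-bromo-3-methylhexyl]-1,4-dimethoxy-3-methylnaphthalene; 24 (2R,6S)-6-methyl-9-{(1R,3S)-3-[(2R)-6-methylheptan-2-yl]cyclopentyl}nonan-2-yl 4-methylbenzenesulfonate
Product: 26 1,4-dimethoxy-2-methyl-3-[(3S,7S,11R)-3,7,11-trimethyl-14-{(1R,3S)-3-[(2R)-6-methylheptan-2-yl]cyclopentyl}tetradecyl]naphthalene, via alkylmagnesium bromide 25 (not isolated)
Conditions: 7, Mg, THF, 40 °C (25, 1.5 equiv); then 24, CuI (10 mol %), TMEDA (20 mol %), LiOMe (1 equiv), THF, 0 °C
Reagents that add atoms: none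
Why: Transmetalation of the primary alkylmagnesium bromide 25 to copper gives an alkylcuprate that attacks C-7′ of tosylate 24 from the side opposite the leaving group (SN2-type oxidative addition, then reductive elimination), so the C-6′–C-7′ bond forms with inversion. The closest known reaction type is the copper-catalysed cross-coupling of alkyl Grignard reagents with unactivated secondary alkyl tosylates, the catalytic form of the cuprate–tosylate displacement. No ring is closed. The one new stereocentre, C-7′, is controlled by the configuration of the tosylate carbon, which stems from (R)-propylene oxide: the (R)-sulfonate should give the (S)-configured methyl branch. The step needs substitution to outrun E2 elimination and any single-electron, stereorandom pathway; a sulfonate rather than a halide leaving group, the TMEDA/LiOMe-modified copper catalyst at 0 °C, an electrophilic carbon flanked only by CH3 and an unbranched CH2, and a nucleophile whose nearest branch is at C-3′ secure this. The quinone is masked as its dimethyl ether, so the tosylate is the only electrophile present.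

Step 16
Reactants: 26 1,4-dimethoxy-2-methyl-3-[(3S,7S,11R)-3,7,11-trimethyl-14-{(1R,3S)-3-[(2R)-6-methylheptan-2-yl]cyclopentyl}tetradecyl]naphthalene
Product: 27 2-methyl-3-[(3S,7S,11R)-3,7,11-trimethyl-14-{(1R,3S)-3-[(2R)-6-methylheptan-2-yl]cyclopentyl}tetradecyl]naphthalene-1,4-dione
Conditions: (NH4)2Ce(NO3)6, MeCN/H2O, 0 °C
Reagents that add atoms: water, O
Why: Oxidative demethylation of the 1,4-dimethoxynaphthalene releases the 1,4-naphthoquinone (the carbonyl oxygens come from water); the saturated side chain is inert.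

**Compound list**
1 | 2-bromo-1,4-dimethoxy-3-methylnaphthalene | COc1c(Br)c(C)c(OC)c2ccccc12 | starting material
2 | (S)-citronellyl bromide, (6S)-8-bromo-2,6-dimethyloct-2-ene | BrCC[C@@H](C)CCC=C(C)C | starting material
3 | (1,4-dimethoxy-3-methylnaphthalen-2-yl)magnesium bromide | COc1c([Mg]Br)c(C)c(OC)c2ccccc12 | intermediate (not isolated)
4 | 2-[(3S)-3,7-dimethyloct-6-en-1-yl]-1,4-dimethoxy-3-methylnaphthalene | COc1c(C)c(CC[C@@H](C)CCC=C(C)C)c(OC)c2ccccc12 | intermediate
5 | (4R)-6-(1,4-dimethoxy-3-methylnaphthalen-2-yl)-4-methylhexanal | COc1c(C)c(CC[C@@H](C)CCC=O)c(OC)c2ccccc12 | intermediate (not isolated)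
6 | (4R)-6-(1,4-dimethoxy-3-methylnaphthalen-2-yl)-4-methylhexan-1-ol | COc1c(C)c(CC[C@@H](C)CCCO)c(OC)c2ccccc12 | intermediate
7 | 2-[(3R)-6-bromo-3-methylhexyl]-1,4-dimethoxy-3-methylnaphthalene | COc1c(C)c(CC[C@@H](C)CCCBr)c(OC)c2ccccc12 | intermediate
8 | (R)-propylene oxide, (2R)-2-methyloxirane | C[C@@H]1CO1 | starting material
9 | [(3S)-3,7-dimethyloct-6-en-1-yl]magnesium bromide | Br[Mg]CC[C@@H](C)CCC=C(C)C | intermediate (not isolated)
10 | (2R,6R)-6,10-dimethylundec-9-en-2-ol | C[C@@H](O)CCC[C@@H](C)CCC=C(C)C | intermediate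
11 | tert-butyl{[(2R,6R)-6,10-dimethylundec-9-en-2-yl]oxy}dimethylsilane | C[C@@H](O[Si](C)(C)C(C)(C)C)CCC[C@@H](C)CCC=C(C)C | intermediate
12 | (4R,8R)-8-[(tert-butyldimethylsilyl)oxy]-4-methylnonanal | C[C@@H](O[Si](C)(C)C(C)(C)C)CCC[C@@H](C)CCC=O | intermediate (not isolated)
13 | (4R,8R)-8-[(tert-butyldimethylsilyl)oxy]-4-methylnonan-1-ol | C[C@@H](O[Si](C)(C)C(C)(C)C)CCC[C@@H](C)CCCO | intermediate
14 | {[(2R,6R)-9-bromo-6-methylnonan-2-yl]oxy}(tert-butyl)dimethylsilane | C[C@@H](O[Si](C)(C)C(C)(C)C)CCC[C@@H](C)CCCBr | intermediate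
15 | acrolein, prop-2-enal | C=CC=O | starting material
16 | {(4R,8R)-8-[(tert-butyldimethylsilyl)oxy]-4-methylnonyl}magnesium bromide | C[C@@H](O[Si](C)(C)C(C)(C)C)CCC[C@@H](C)CCC[Mg]Br | intermediate (not isolated)
17 | (7S,11R)-11-[(tert-butyldimethylsilyl)oxy]-7-methyldodec-1-en-3-ol (both C-3 epimers) | C[C@@H](O[Si](C)(C)C(C)(C)C)CCC[C@@H](C)CCCC(O)C=C | intermediate
18 | (7R,11R)-11-[(tert-butyldimethylsilyl)oxy]-7-methyldodec-1-en-3-one | C[C@@H](O[Si](C)(C)C(C)(C)C)CCC[C@@H](C)CCCC(=O)C=C | intermediate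
19 | (R)-citronellal, (3R)-3,7-dimethyloct-6-enal | O=CC[C@H](C)CCC=C(C)C | starting material
20 | (2R,9R,13R)-13-[(tert-butyldimethylsilyl)oxy]-9-methyl-2-[(2R)-6-methylhept-5-en-2-yl]-5-oxotetradecanal | C[C@@H](O[Si](C)(C)C(C)(C)C)CCC[C@@H](C)CCCC(=O)CC[C@H]([C@H](C)CCC=C(C)C)C=O | intermediate
21 | tert-butyl(dimethyl){[(2R,6S)-6-methyl-9-{(3R)-3-[(2R)-6-methylhept-5-en-2-yl]cyclopent-1-en-1-yl}nonan-2-yl]oxy}silane | C[C@@H](O[Si](C)(C)C(C)(C)C)CCC[C@@H](C)CCCC1=C[C@@H]([C@H](C)CCC=C(C)C)CC1 | intermediate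
22 | tert-butyl(dimethyl){[(2R,6S)-6-methyl-9-{(1R,3S)-3-[(2R)-6-methylheptan-2-yl]cyclopentyl}nonan-2-yl]oxy}silane | C[C@@H](O[Si](C)(C)C(C)(C)C)CCC[C@@H](C)CCC[C@@H]1CC[C@H]([C@H](C)CCCC(C)C)C1 | intermediate
23 | (2R,6S)-6-methyl-9-{(1R,3S)-3-[(2R)-6-methylheptan-2-yl]cyclopentyl}nonan-2-ol | C[C@@H](O)CCC[C@@H](C)CCC[C@@H]1CC[C@H]([C@H](C)CCCC(C)C)C1 | intermediate
24 | (2R,6S)-6-methyl-9-{(1R,3S)-3-[(2R)-6-methylheptan-2-yl]cyclopentyl}nonan-2-yl 4-methylbenzenesulfonate | C[C@@H](OS(=O)(=O)c1ccc(C)cc1)CCC[C@@H](C)CCC[C@@H]1CC[C@H]([C@H](C)CCCC(C)C)C1 | intermediate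
25 | [(4R)-6-(1,4-dimethoxy-3-methylnaphthalen-2-yl)-4-methylhexyl]magnesium bromide | COc1c(C)c(CC[C@@H](C)CCC[Mg]Br)c(OC)c2ccccc12 | intermediate (not isolated)
26 | 1,4-dimethoxy-2-methyl-3-[(3S,7S,11R)-3,7,11-trimethyl-14-{(1R,3S)-3-[(2R)-6-methylheptan-2-yl]cyclopentyl}tetradecyl]naphthalene | COc1c(C)c(CC[C@@H](C)CCC[C@@H](C)CCC[C@@H](C)CCC[C@@H]3CC[C@H]([C@H](C)CCCC(C)C)C3)c(OC)c2ccccc12 | intermediate
27 | 2-methyl-3-[(3S,7S,11R)-3,7,11-trimethyl-14-{(1R,3S)-3-[(2R)-6-methylheptan-2-yl]cyclopentyl}tetradecyl]naphthalene-1,4-dione | CC1=C(CC[C@@H](C)CCC[C@@H](C)CCC[C@@H](C)CCC[C@@H]2CC[C@H]([C@H](C)CCCC(C)C)C2)C(=O)c2ccccc2C1=O | target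

**Summary**
Total step count: 16. Longest linear sequence: 13 steps (steps 4 to 16, from (S)-citronellyl bromide 2).

**Steps most likely to fail, with fallbacks**

Step 12. What may go wrong is weak facial discrimination in the delivery of H2 to the ring alkene, because the allylic substituent can sit pseudo-equatorially and shield its face only partly. Double-bond migration on the catalyst before reduction would also scramble ring C-3. The fallback sets out from 21 and returns at 22. Hydroboration of both trisubstituted alkenes of 21 (BH3·SMe2, THF, 0 °C to rt; then NaOH, H2O2) should give the diol F1. Boron, the bulky end of the reagent, bonds to ring C-2 next to the stereocentre, so this irreversible syn addition should occur anti to the C-3 substituent and place the C-1 chain cis to it. Treatment with NaH, CS2 and MeI should give the bis(S-methyl xanthate) F2. Barton–McCombie deoxygenation (Bu3SnH, AIBN, toluene, 110 °C) then removes both auxiliary oxygens and gives 22.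

Step 15. What may go wrong is β-elimination of the secondary sulfonate by the basic organometallic, homocoupling of the Grignard reagent, or partial loss of stereospecificity through electron transfer. The fallback sets out from 7 and 23 and returns at 26; it uses a softer, far less basic sulfonyl-stabilised carbanion. Bromide 7 with PhSO2Na (DMF, 60 °C) should give the phenyl sulfone F3. Alcohol 23 with Tf2O and 2,6-lutidine (CH2Cl2, −78 °C) should give the triflate F4, which is used at once. Lithiated F3 (n-BuLi, THF/HMPA, −78 °C) should displace the triflate with inversion to give the coupled sulfone F5, a mixture of epimers at the sulfonyl carbon. Reductive desulfonylation (Na(Hg), Na2HPO4, MeOH) then gives 26.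

Step 11. What may go wrong is intermolecular carbonyl coupling, arrest at the pinacol stage, or enolisation of the α-branched aldehyde on the Lewis-acidic titanium surface with epimerisation of ring C-3. The fallback sets out from 20 and returns at 21. Non-basic Takai–Lombardo methylenation of both carbonyl groups (Zn, CH2Br2, TiCl4, THF, 0 °C) should give the diene F6. Ring-closing metathesis with the second-generation Grubbs catalyst (CH2Cl2, 40 °C) between the vinyl group and the 1,1-disubstituted alkene should then close the cyclopentene 21; the trisubstituted side-chain alkene is expected to react far more slowly.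

**Further compounds**
F1 | step 12 | diol from 21: silyl ether 22 with one extra OH on ring C-2 (trans to both ring substituents) and one at C-5 of the heptyl group (both epimers) | C[C@@H](O[Si](C)(C)C(C)(C)C)CCC[C@@H](C)CCC[C@@H]1CC[C@H]([C@H](C)CCC(O)C(C)C)[C@H]1O
F2 | step 12 | bis(S-methyl xanthate) of F1 | C[C@@H](O[Si](C)(C)C(C)(C)C)CCC[C@@H](C)CCC[C@@H]1CC[C@H]([C@H](C)CCC(OC(=S)SC)C(C)C)[C@H]1OC(=S)SC
F3 | step 15 | 1,4-dimethoxy-2-methyl-3-[(3R)-3-methyl-6-(phenylsulfonyl)hexyl]naphthalene | COc1c(C)c(CC[C@@H](C)CCCS(=O)(=O)c3ccccc3)c(OC)c2ccccc12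
F4 | step 15 | (2R,6S)-6-methyl-9-{(1R,3S)-3-[(2R)-6-methylheptan-2-yl]cyclopentyl}nonan-2-yl trifluoromethanesulfonate | C[C@@H](OS(=O)(=O)C(F)(F)F)CCC[C@@H](C)CCC[C@@H]1CC[C@H]([C@H](C)CCCC(C)C)C1
F5 | step 15 | 1,4-dimethoxy-2-methyl-3-[(3R,7S,11S)-3,7,11-trimethyl-6-(phenylsulfonyl)-14-{(1R,3S)-3-[(2R)-6-methylheptan-2-yl]cyclopentyl}tetradecyl]naphthalene (both C-6′ epimers) | COc1c(C)c(CC[C@@H](C)CCC([C@@H](C)CCC[C@@H](C)CCC[C@@H]3CC[C@H]([C@H](C)CCCC(C)C)C3)S(=O)(=O)c4ccccc4)c(OC)c2ccccc12
F6 | step 11 | tert-butyl(dimethyl){[(2R,6S,13S)-6-methyl-10-methylidene-13-[(2R)-6-methylhept-5-en-2-yl]pentadec-14-en-2-yl]oxy}silane | C[C@@H](O[Si](C)(C)C(C)(C)C)CCC[C@@H](C)CCCC(=C)CC[C@H]([C@H](C)CCC=C(C)C)C=C
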